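Count in percent of the substrate charged, the unit of the tables, and take target with isomer of the product as one pool that the flask fills.

common to all: gas 0.57 mM (held); second catalyst 6.7 µM

| charge | substrate | free catalyst | remark | time |
|---|---|---|---|---|
| beta | 1 mM | 23 µM | run made earlier |  |
| zeta | 1 mM | 40 µM | run made earlier |  |
| delta | 1 mM | 44 µM | run made earlier |  |
| north-west | 1.0 mM | 30 µM |  | 10 min |
| west | 1.0 mM | 50 µM |  | 10 min |
| east | 1.0 mM | 60 µM |  | 10 min |

| run | time / min | target / % |
|---|---|---|
| beta | 0.833 | 6 |
| beta | 1.50 | 11 |
| beta | 3.00 | 29 |
| beta | 5.00 | 39 |
| beta | 10.0 | 47 |
| zeta | 2.00 | 15 |
| zeta | 4.00 | 32 |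
| zeta | 6.00 | 43 |
| zeta | 8.00 | 45 |
| zeta | 10.0 | 46 |
| delta | 0.833 | 7 |
| delta | 2.50 | 22 |
| delta | 5.00 | 42 |
| delta | 8.00 | 49 |
| delta | 10.0 | 48 |

(standard deviation of a reading: 1.5 percentage points)

- at the start none of partner is dissolved
- the numbers in the tables scatter with a standard deviation of 1.5 percentage points
- on the list of suspects stand: target + free catalyst <-> isomer of the product + free catalyst; 2 partner -> self-condensation product; gas <-> partner; second catalyst + open intermediate <-> catalyst intermediate; substrate + free catalyst -> free catalyst + open intermediate; partner + catalyst intermediate -> second catalyst + target
- "hardly changes" means that all values lie within two and a half points (for a concentration: within two and a half percent of the largest)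

* amount of target at the end, in percent of the substrate charged for north-west, west, east, in this order
* how that number moves from the first to the last of them (rises all the way / rises, then falls / hardly changes / falls, then rises / falls all the way)

Treat the exchange of target with isomer of the product over free catalyst as standing at equilibrium, and reckon with what that leaves free. The target share s 47.0%, the percent of a full pool that stands as target at that equilibrium, is read here as the mean of the last readings of the beta, zeta and delta runs, and it carries their scatter of 1.5 percentage points.

Turn free catalyst first. By hand, it speeds the exchange both ways, so the pool reaches equilibrium sooner, but the equilibrium stays where it stands. The runs show this: at 23 µM, 40 µM and 44 µM they end at 47%, 46% and 48%.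

Turn time next. By hand, longer adds target while the pool fills and adds nothing once it is full. The zeta run goes from 45% at 8.00 min to 46% at 10.0 min, and the delta run from 49% to 48% over the same stretch, steps about the size of the scatter.

So reckon 47.0% for north-west, west and east alike. The forecast gives 47%, 47% and 46%, hardly changes, on the ground that “More free catalyst only reaches that equilibrium faster.” Its east point lies a little below this reckoning.

The flask gives 47.6%, 47.6% and 47.6%: hardly changes.

    target + free catalyst ⇌ isomer of the product + free catalyst, rate k1*[free catalyst]*[target] forward; the back reaction follows from the equilibrium constant (K = 1.10, k = 2200 /M/s)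
    2 partner → self-condensation product (k = 14.0 /M/s)
    gas ⇌ partner, rate k3*(csat - [partner]) (kL = 0.0480 /s)
    second catalyst + open intermediate ⇌ catalyst intermediate (K = 34000 /M, k = 6100 /M/s)
    substrate + free catalyst → free catalyst + open intermediate (k = 610 /M/s)
    partner + catalyst intermediate → second catalyst + target (k = 1300 /M/s)

In north-west the exchange is the main reason target ends at 47.6%, for the same run without it ends at >99.9%. Its forward half-life of 0.18 min there is short against 10 min, and the reading s leaves 53.0% for the isomer of the product, where north-west holds 52.4%. East, with twice the free catalyst of north-west, takes the same s of 47.0% and ends at 47.6%, while without the exchange it ends at >99.9%.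

The readings are calculated for substances that don't exist, and the scatter is random.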